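**Retrosynthetic overview**
1. The C8 carbinol comes from an 8-ketone and MeMgBr; the ketone comes from allylic oxidation and conjugate reduction of a Δ6-octalin; the C20 methyl comes from an angular formyl group.
2. Rings A and B are formed together by one intramolecular Diels–Alder reaction of an acyclic trienal: C5–C10 closes ring A through the C1–C4 chain, and C8–C9 completes ring B.
3. Enabling feature: C5–C10 is the fusion bond shared by rings A and B, and the quaternary C10 carries a one-carbon group (C20) that can be a formyl group. C9=C10 then becomes an α-branched enal dienophile with the whole side chain on C9, and C5–C8 becomes a diene.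
4. The trienal comes from a directed aldol condensation of a (5R)-bromodienal (C1–C8, C10, C20) with an aldehyde cut from (R)-linalool (C9, C11–C16; C13 bought).
5. C3–Br is set by organocatalytic α-bromination and is the only catalyst-made stereocentre; C5, C9 and C10 are relayed from it in the key step, and C8 follows by substrate control.

Key step: step 11

Remark: C1–C20 in the text are the labdane numbers of the target (C17 on C8, C18/C19 on C4, C20 on C10).
Assumption: the (2R,5R)-catalyst in step 2 is the enantiomer that gives the (S)-bromoaldehyde; if the sense of induction is the reverse, the (2S,5S)-catalyst is used.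
Assumption: compounds 1, 3, 8 and (R)-linalool of high enantiomeric purity are bought.

**Route**

Step 1
Reactants: 1 2,2-dimethylpent-4-enenitrile
Product: 2 2,2-dimethyl-4-oxobutanenitrile
Conditions: O3, CH2Cl2, −78 °C; then Me2S, −78 °C to rt
Reagents that add atoms: ozone, [O-][O+]=O
Why: Ozonolysis with reductive work-up cleaves the only alkene to the aldehyde (C2), and the nitrile is inert.

Step 2
Reactants: 2 2,2-dimethyl-4-oxobutanenitrile; 3 [2-(1,3-dioxolan-2-yl)ethyl]triphenylphosphonium bromide
Product: 5 (3R,4Z)-3-bromo-6-(1,3-dioxolan-2-yl)-2,2-dimethylhex-4-enenitrile, via (S)-bromoaldehyde 4 (not isolated)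
Conditions: (2R,5R)-2,5-diphenylpyrrolidine (20 mol%), 4,4-dibromo-2,6-di-tert-butylcyclohexa-2,5-dienone, PhCO2H, H2O, CH2Cl2/pentane, −40 °C; cold silica filtration; then addition to the ylide from 3 and NaN(SiMe3)2, THF, −78 to 0 °C
Reagents that add atoms: 4,4-dibromo-2,6-di-tert-butylcyclohexa-2,5-dienone, CC(C)(C)C1=CC(Br)(Br)C=C(C(C)(C)C)C1=O
Why: Enamine-catalysed enantioselective α-bromination sets C3 (bromine enters the enamine face left open by the C2-symmetric pyrrolidine), and the labile bromoaldehyde is trapped at once by Wittig olefination with the non-stabilised ylide that brings C1, C10 and the masked C20 aldehyde.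

Step 3
Reactants: 5 (3R,4Z)-3-bromo-6-(1,3-dioxolan-2-yl)-2,2-dimethylhex-4-enenitrile
Product: 6 (3R)-3-bromo-6-(1,3-dioxolan-2-yl)-2,2-dimethylhexanenitrile
Conditions: KO2CN=NCO2K, AcOH, MeOH/CH2Cl2, 0 °C to rt
Reagents that add atoms: none
Why: Diimide reduction saturates the cis-alkene by concerted syn hydrogen transfer, without hydrogenolysis or allylic shift of the neighbouring C–Br bond, so C3 is untouched.

Step 4
Reactants: 6 (3R)-3-bromo-6-(1,3-dioxolan-2-yl)-2,2-dimethylhexanenitrile
Product: 7 (3R)-3-bromo-6-(1,3-dioxolan-2-yl)-2,2-dimethylhexanal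
Conditions: iBu2AlH, toluene, −78 °C; then aq. tartaric acid, 0 °C
Reagents that add atoms: water, O
Why: Partial reduction of the tertiary nitrile with iBu2AlH stops at the N-aluminoimine, which is hydrolysed to the aldehyde (C5); there is no α-hydrogen, so the β-bromide cannot eliminate.

Step 5
Reactants: 7 (3R)-3-bromo-6-(1,3-dioxolan-2-yl)-2,2-dimethylhexanal; 8 diethyl allylphosphonate
Product: 9 2-[(4R,6E)-4-bromo-5,5-dimethylnona-6,8-dien-1-yl]-1,3-dioxolane
Conditions: 8, n-BuLi, THF, −78 °C; then 7; then HMPA, −78 °C to rt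
Reagents that add atoms: none
Why: Horner–Wadsworth–Emmons-type olefination with the lithiated allylphosphonate should give the terminal (E)-1,3-diene (C5–C8), the E geometry being favoured by the bulky quaternary group on the aldehyde.

Step 6
Reactants: 9 2-[(4R,6E)-4-bromo-5,5-dimethylnona-6,8-dien-1-yl]-1,3-dioxolane
Product: 10 (5R,7E)-5-bromo-6,6-dimethyldeca-7,9-dienal
Conditions: pyridinium p-toluenesulfonate, acetone/H2O, 50 °C
Reagents that add atoms: water, O
Why: Mild acid-catalysed acetal hydrolysis frees the C20 aldehyde and leaves the diene and the secondary bromide alone.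

Step 7
Reactants: 11 (R)-linalool
Product: 12 (3R)-3,7-dimethyl-3-[(triethylsilyl)oxy]octa-1,6-diene
Conditions: Et3SiOTf, 2,6-lutidine, CH2Cl2, −78 to 0 °C
Reagents that add atoms: triethylsilyl trifluoromethanesulfonate, CC[Si](CC)(CC)OS(=O)(=O)C(F)(F)F
Why: Silylation of the tertiary alcohol with the silyl triflate protects C13–OH without touching the stereocentre.

Step 8
Reactants: 12 (3R)-3,7-dimethyl-3-[(triethylsilyl)oxy]octa-1,6-diene
Product: 13 (4R)-4-methyl-4-[(triethylsilyl)oxy]hex-5-enal
Conditions: O3 (1 equiv), CH2Cl2/MeOH, −78 °C; then Me2S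
Reagents that add atoms: ozone, [O-][O+]=O
Why: Ozonolysis with one equivalent of ozone should cleave the electron-rich trisubstituted alkene in preference to the monosubstituted vinyl group and give the C9 aldehyde.

Step 9
Reactants: 10 (5R,7E)-5-bromo-6,6-dimethyldeca-7,9-dienal
Product: 14 (5R,7E)-5-bromo-N-cyclohexyl-6,6-dimethyldeca-7,9-dien-1-imine
Conditions: cyclohexylamine, MgSO4, Et2O, 0 °C to rt; used crude
Reagents that add atoms: cyclohexylamine, NC1CCCCC1
Why: Imine condensation turns the aldehyde into the aldimine needed for a directed aldol reaction.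

Step 10
Reactants: 14 (5R,7E)-5-bromo-N-cyclohexyl-6,6-dimethyldeca-7,9-dien-1-imine; 13 (4R)-4-methyl-4-[(triethylsilyl)oxy]hex-5-enal
Product: 16 (2E,6R)-2-[(3R,5E)-3-bromo-4,4-dimethylocta-5,7-dien-1-yl]-6-methyl-6-[(triethylsilyl)oxy]octa-2,7-dienal, via β-hydroxy imine 15 (not isolated)
Conditions: LiN(iPr)2, THF, −78 °C; then 13, −78 to −20 °C; then aq. oxalic acid, rt
Reagents that add atoms: none
Why: Directed aldol condensation through the lithiated aldimine avoids self-condensation of either aldehyde, and acid hydrolysis with dehydration should give the more stable (E)-2-alkylidene aldehyde (formyl trans to C11).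

Step 11
Reactants: 16 (2E,6R)-2-[(3R,5E)-3-bromo-4,4-dimethylocta-5,7-dien-1-yl]-6-methyl-6-[(triethylsilyl)oxy]octa-2,7-dienal
Product: 17 (2R,4aR,5S,8aS)-2-bromo-1,1-dimethyl-5-[(3R)-3-methyl-3-[(triethylsilyl)oxy]pent-4-en-1-yl]-1,3,4,5,6,8a-hexahydronaphthalene-4a(2H)-carbaldehyde
Conditions: Me2AlCl (0.3 equiv), CH2Cl2, −78 to −20 °C
Reagents that add atoms: none
Why: Type 1 intramolecular Diels–Alder reaction: the Lewis-acid-bound α-branched enal (C9=C10, formyl = C20) adds across the diene C5=C6–C7=C8 in one concerted, asynchronous [4+2] event that forms C5–C10 and C8–C9; the closest known reaction type is the Lewis-acid-promoted cyclisation of decatrienals whose formyl group sits on the tether-bearing dienophile carbon, which gives trans-fused octalins with an angular formyl group. Ring A is closed through the four-carbon tether C1–C4 in a chair-like six-membered array with the tether anti to the diene, and ring B is the new cyclohexene. C5 and C10 are set by the endo orientation of the formyl group, which puts the geminal tether exo and gives the trans ring fusion; C9 is set by the (E) geometry of the enal, transferred suprafacially, so that H9 is cis and the side chain trans to C20, with the side chain exo. The absolute sense comes from C3: the bromide next to the gem-dimethyl group takes the equatorial place in the chair-like tether and so selects one diene face. The step needs endo over exo and one π-face; the first should be secured by the coordinated formyl group and the exo placement of both bulky groups, the second by the equatorial bromide.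

Step 12
Reactants: 17 (the angular aldehyde)
Product: 18 p-toluenesulfonylhydrazone of 17
Conditions: TsNHNH2, EtOH, rt to 50 °C
Reagents that add atoms: p-toluenesulfonyl hydrazide, Cc1ccc(S(=O)(=O)NN)cc1
Why: Condensation of the only carbonyl group gives the tosylhydrazone needed for deoxygenation of C20.

Step 13
Reactants: 18 p-toluenesulfonylhydrazone of 17
Product: 19 (1S,4aS,6R,8aS)-6-bromo-5,5,8a-trimethyl-1-[(3R)-3-methyl-3-[(triethylsilyl)oxy]pent-4-en-1-yl]-1,2,4a,5,6,7,8,8a-octahydronaphthalene
Conditions: catecholborane, CHCl3, 0 °C; then NaOAc·3H2O, reflux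
Reagents that add atoms: none
Why: Wolff–Kishner-type reduction of the tosylhydrazone (hydride addition, loss of sulfinate, then loss of N2 from the diazene) turns the formyl group into the C20 methyl under conditions that should spare the bromide, the alkenes and the silyl ether.

Step 14
Reactants: 19 (the Δ6-octalin)
Product: 20 (1R,4aS,6R,8aR)-6-bromo-5,5,8a-trimethyl-1-[(3R)-3-methyl-3-[(triethylsilyl)oxy]pent-4-en-1-yl]-4a,5,6,7,8,8a-hexahydronaphthalen-2(1H)-one
Conditions: Rh2(cap)4 (cap = caprolactamate, 1 mol%), t-BuOOH, K2CO3, CH2Cl2, rt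
Reagents that add atoms: tert-butyl hydroperoxide, CC(C)(C)OO
Why: Radical allylic oxidation: the peroxy radical should abstract the accessible allylic hydrogen at C8 (the C5–H is tertiary and flanked by two quaternary carbons) and the allyl radical should be oxygenated at its less hindered end, giving the 6-en-8-one; the side-chain vinyl group has no allylic hydrogen.

Step 15
Reactants: 20 (the enone)
Product: 21 (1R,4aS,6R,8aR)-6-bromo-5,5,8a-trimethyl-1-[(3R)-3-methyl-3-[(triethylsilyl)oxy]pent-4-en-1-yl]octahydronaphthalen-2(1H)-one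
Conditions: [(Ph3P)CuH]6, toluene/THF, H2O (2 equiv), rt
Reagents that add atoms: none
Why: Copper hydride conjugate reduction saturates only the enone C6=C7 bond, leaves the vinyl group and the bromide alone, and forms the enolate away from C9, so the axial C9 side chain should not epimerise.

Step 16
Reactants: 21 (the 8-ketone)
Product: 22 (1R,2R,4aS,6R,8aR)-6-bromo-2,5,5,8a-tetramethyl-1-[(3R)-3-methyl-3-[(triethylsilyl)oxy]pent-4-en-1-yl]decahydronaphthalen-2-ol
Conditions: MeMgBr, CeCl3, THF, −78 °C
Reagents that add atoms: methylmagnesium bromide, C[Mg]Br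
Why: 1,2-Addition of the organocerium reagent: the face of the C8 carbonyl syn to the axial C20 methyl is blocked by the 1,3-diaxial contact, so methyl should enter equatorially and leave the C8–OH axial and cis to C20 as in the target, while CeCl3 suppresses enolisation towards C9.

Step 17
Reactants: 22 (the silyl ether of the target)
Product: 23 (1R,2R,4aS,6R,8aR)-6-bromo-1-[(3R)-3-hydroxy-3-methylpent-4-en-1-yl]-2,5,5,8a-tetramethyldecahydronaphthalen-2-ol (CNP0150870.1)
Conditions: Bu4NF, THF, 0 °C to rt
Reagents that add atoms: none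
Why: Fluoride desilylation frees the C13 tertiary allylic alcohol; the equatorial C3 bromide has no anti-periplanar hydrogen and should survive the mildly basic conditions.

**Compound list**
1 | 2,2-dimethylpent-4-enenitrile | C=CCC(C)(C)C#N | starting material
2 | 2,2-dimethyl-4-oxobutanenitrile | O=CCC(C)(C)C#N | intermediate
3 | [2-(1,3-dioxolan-2-yl)ethyl]triphenylphosphonium bromide | [Br-].C1COC(CC[P+](c2ccccc2)(c2ccccc2)c2ccccc2)O1 | starting material
4 | (2S)-2-bromo-3-cyano-3-methylbutanal | O=C[C@@H](Br)C(C)(C)C#N | intermediate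
5 | (3R,4Z)-3-bromo-6-(1,3-dioxolan-2-yl)-2,2-dimethylhex-4-enenitrile | N#CC(C)(C)[C@H](Br)/C=C\CC1OCCO1 | intermediate
6 | (3R)-3-bromo-6-(1,3-dioxolan-2-yl)-2,2-dimethylhexanenitrile | N#CC(C)(C)[C@H](Br)CCCC1OCCO1 | intermediate
7 | (3R)-3-bromo-6-(1,3-dioxolan-2-yl)-2,2-dimethylhexanal | O=CC(C)(C)[C@H](Br)CCCC1OCCO1 | intermediate
8 | diethyl allylphosphonate | C=CCP(=O)(OCC)OCC | starting material
9 | 2-[(4R,6E)-4-bromo-5,5-dimethylnona-6,8-dien-1-yl]-1,3-dioxolane | C=C/C=C/C(C)(C)[C@H](Br)CCCC1OCCO1 | intermediate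
10 | (5R,7E)-5-bromo-6,6-dimethyldeca-7,9-dienal | C=C/C=C/C(C)(C)[C@H](Br)CCCC=O | intermediate
11 | (R)-linalool | C=C[C@](C)(O)CCC=C(C)C | starting material
12 | (3R)-3,7-dimethyl-3-[(triethylsilyl)oxy]octa-1,6-diene | C=C[C@](C)(O[Si](CC)(CC)CC)CCC=C(C)C | intermediate
13 | (4R)-4-methyl-4-[(triethylsilyl)oxy]hex-5-enal | C=C[C@](C)(O[Si](CC)(CC)CC)CCC=O | intermediate
14 | (5R,7E)-5-bromo-N-cyclohexyl-6,6-dimethyldeca-7,9-dien-1-imine | C=C/C=C/C(C)(C)[C@H](Br)CCC/C=N/C1CCCCC1 | intermediate
15 | β-hydroxy imine (aldol adduct of 14 and 13; mixture at the two new carbinol/α centres) | C=C/C=C/C(C)(C)[C@H](Br)CCC(/C=N/C1CCCCC1)C(O)CC[C@](C)(C=C)O[Si](CC)(CC)CC | intermediate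
16 | (2E,6R)-2-[(3R,5E)-3-bromo-4,4-dimethylocta-5,7-dien-1-yl]-6-methyl-6-[(triethylsilyl)oxy]octa-2,7-dienal | C=C[C@](C)(O[Si](CC)(CC)CC)CC/C=C(/C=O)CC[C@@H](Br)C(C)(C)/C=C/C=C | intermediate
17 | (2R,4aR,5S,8aS)-2-bromo-1,1-dimethyl-5-[(3R)-3-methyl-3-[(triethylsilyl)oxy]pent-4-en-1-yl]-1,3,4,5,6,8a-hexahydronaphthalene-4a(2H)-carbaldehyde | C=C[C@](C)(O[Si](CC)(CC)CC)CC[C@@H]1[C@]2(C=O)CC[C@@H](Br)C(C)(C)[C@H]2C=CC1 | intermediate
18 | p-toluenesulfonylhydrazone of 17 | C=C[C@](C)(O[Si](CC)(CC)CC)CC[C@@H]1[C@]2(/C=N/NS(=O)(=O)c3ccc(C)cc3)CC[C@@H](Br)C(C)(C)[C@H]2C=CC1 | intermediate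
19 | (1S,4aS,6R,8aS)-6-bromo-5,5,8a-trimethyl-1-[(3R)-3-methyl-3-[(triethylsilyl)oxy]pent-4-en-1-yl]-1,2,4a,5,6,7,8,8a-octahydronaphthalene | C=C[C@](C)(O[Si](CC)(CC)CC)CC[C@@H]1[C@]2(C)CC[C@@H](Br)C(C)(C)[C@H]2C=CC1 | intermediate
20 | (1R,4aS,6R,8aR)-6-bromo-5,5,8a-trimethyl-1-[(3R)-3-methyl-3-[(triethylsilyl)oxy]pent-4-en-1-yl]-4a,5,6,7,8,8a-hexahydronaphthalen-2(1H)-one | C=C[C@](C)(O[Si](CC)(CC)CC)CC[C@@H]1[C@]2(C)CC[C@@H](Br)C(C)(C)[C@H]2C=CC1=O | intermediate
21 | (1R,4aS,6R,8aR)-6-bromo-5,5,8a-trimethyl-1-[(3R)-3-methyl-3-[(triethylsilyl)oxy]pent-4-en-1-yl]octahydronaphthalen-2(1H)-one | C=C[C@](C)(O[Si](CC)(CC)CC)CC[C@@H]1[C@]2(C)CC[C@@H](Br)C(C)(C)[C@H]2CCC1=O | intermediate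
22 | (1R,2R,4aS,6R,8aR)-6-bromo-2,5,5,8a-tetramethyl-1-[(3R)-3-methyl-3-[(triethylsilyl)oxy]pent-4-en-1-yl]decahydronaphthalen-2-ol | C=C[C@](C)(O[Si](CC)(CC)CC)CC[C@@H]1[C@]2(C)CC[C@@H](Br)C(C)(C)[C@H]2CC[C@@]1(C)O | intermediate
23 | (1R,2R,4aS,6R,8aR)-6-bromo-1-[(3R)-3-hydroxy-3-methylpent-4-en-1-yl]-2,5,5,8a-tetramethyldecahydronaphthalen-2-ol | C=C[C@](C)(O)CC[C@@H]1[C@]2(C)CC[C@@H](Br)C(C)(C)[C@H]2CC[C@@]1(C)O | target

**Totals**
Total step count: 17. Longest linear sequence: 15 steps (steps 1–6 and 9–17).

**Steps most likely to fail, with fallbacks**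

Step 11. What may go wrong: loss of endo and π-facial control, or slow closure against the developing 1,3-diaxial contact between C20 and the axial C4 methyl, with ionisation of the tertiary allylic silyl ether by the aluminium Lewis acid as a side process. The fallback sets out from 16 and changes the dienophile from a Lewis-acid complex to a cation (ionic Diels–Alder reaction). Compound 16 is acetalised with 1,2-bis(trimethylsilyloxy)ethane and catalytic Me3SiOTf in CH2Cl2 at −78 °C to the ethylene acetal of 16 F1. On warming to −40 °C the same catalyst opens the acetal to an alkoxy-allyl cation, a much stronger dienophile with a strong endo preference, which should close to the ethylene acetal of 17 F2. Hydrolysis with pyridinium p-toluenesulfonate in wet acetone returns to the route at 17.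

Step 2. What may go wrong: deprotonation of the α-bromoaldehyde by the basic ylide (erosion of the C3 configuration, debromination), and allylic shift of the bromide in 5 before it is reduced. The fallback sets out from 4 and replaces olefination and diimide reduction by substitution and hydrogenation. The crude bromoaldehyde is reduced in the same flask with NaBH4 to (3S)-3-bromo-4-hydroxy-2,2-dimethylbutanenitrile F3. This is converted with Tf2O and 2,6-lutidine into (2S)-2-bromo-3-cyano-3-methylbutyl trifluoromethanesulfonate F4. SN2 displacement of the primary triflate by the lithium acetylide of 2-ethynyl-1,3-dioxolane (THF/DMPU, −78 °C) gives (3R)-3-bromo-6-(1,3-dioxolan-2-yl)-2,2-dimethylhex-5-ynenitrile F5. Hydrogenation over Pd/C in EtOAc returns to the route at 6.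

Step 14. What may go wrong: hydrogen abstraction at C5 or oxygen capture at C6, which would give the transposed enone, and over-oxidation. The fallback sets out from 19 and uses an ene/[2,3]-sigmatropic pathway instead of a free allyl radical. SeO2 (catalytic) with t-BuOOH in CH2Cl2 should hydroxylate the allylic CH2 at C8 without shifting the alkene, giving the C8 allylic alcohol of 19 F6 (carbinol configuration not controlled). Oxidation with DMP returns to the route at 20.

**Further compounds**
F1 | step 11 | ethylene acetal of 16: 2-[(1E,5R)-1-[(3R,5E)-3-bromo-4,4-dimethylocta-5,7-dien-1-yl]-5-methyl-5-[(triethylsilyl)oxy]hepta-1,6-dien-1-yl]-1,3-dioxolane | C=C[C@](C)(O[Si](CC)(CC)CC)CC/C=C(/C1OCCO1)CC[C@@H](Br)C(C)(C)/C=C/C=C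
F2 | step 11 | ethylene acetal of 17 (angular 1,3-dioxolan-2-yl in place of formyl) | C=C[C@](C)(O[Si](CC)(CC)CC)CC[C@@H]1[C@]2(C3OCCO3)CC[C@@H](Br)C(C)(C)[C@H]2C=CC1
F3 | step 2 | (3S)-3-bromo-4-hydroxy-2,2-dimethylbutanenitrile | OC[C@@H](Br)C(C)(C)C#N
F4 | step 2 | (2S)-2-bromo-3-cyano-3-methylbutyl trifluoromethanesulfonate | O=S(=O)(OC[C@@H](Br)C(C)(C)C#N)C(F)(F)F
F5 | step 2 | (3R)-3-bromo-6-(1,3-dioxolan-2-yl)-2,2-dimethylhex-5-ynenitrile | N#CC(C)(C)[C@H](Br)CC#CC1OCCO1
F6 | step 14 | C8 allylic alcohol of 19: 6-bromo-5,5,8a-trimethyl-1-[(3R)-3-methyl-3-[(triethylsilyl)oxy]pent-4-en-1-yl]-1,2,4a,5,6,7,8,8a-octahydronaphthalen-2-ol | C=C[C@](C)(O[Si](CC)(CC)CC)CC[C@@H]1[C@]2(C)CC[C@@H](Br)C(C)(C)[C@H]2C=CC1O
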